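## Analysis of the target

Target 19 is a 2,3-dihydro-1-benzofuran (O1, C2, C3, C3a, C7a fused to benzene ring A) in which C2 carries a hydrogen and a 4-hydroxyphenyl group (ring B) and C3 carries a hydroxyl and a 2,4-dihydroxybenzoyl group (ring C). C5, para to O1, carries an (E)-3-oxoprop-1-enyl arm that ends in a second 2,4-dihydroxyphenyl ring (ring D). The two stereocentres are adjacent and both S; ring B and the C3 hydroxyl lie on the same face, so ring B is anti to the aroyl group. C3 is fully substituted (ring A carbon, acyl carbon, oxygen, C2), so it cannot be corrected by epimerisation once it is made. The sensitive groups are the 2′-hydroxychalcone of ring D (a Michael acceptor that can close to a flavanone), the tertiary benzylic α-ketol at C3 (open to an acyloin-type 1,2-shift with ring expansion), the C2–O1 bond (a para-hydroxybenzyl aryl ether that can open through a quinone methide or benzylic cation and scramble C2) and five oxidisable phenols. The difficulty is to build the O1–C2–C3 array with absolute and relative control while both ketones stay at the ketone oxidation level. The strategy rests on one feature: C2 is a single carbon bonded only to the phenolic oxygen O1 of ring A, to ring B and to C3, and C3 is a carbinol flanked by C3a and the ring C ketone. C3 therefore reads as one carbonyl of a 1,2-dione that has accepted a carbon nucleophile, and C2 as a one-carbon unit at the carbene oxidation level that makes one C–O and one C–C bond.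

## Retrosynthetic reasoning

**Unmasking (19 from 18 from 17).** The last disconnections are four acetal C–O bonds on rings C and D and one ester C–O bond on ring B. All phenols except the one that becomes O1 must be capped, because any free O–H would compete for the carbene. The resorcinol oxygens are carried as methoxymethyl ethers, which are inert to base, organometallics and oxidants and are removed by mild acid. The ring B oxygen is carried as a pivalate, because an acyloxy group makes the diazo compound less electron-rich and easier to handle. The ester is removed first under base, while the 2′-oxygen of ring D is still capped and flavanone closure is impossible; the acetals are removed last.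

**Enone arm (17 from 14 and 16).** The C5–CH= bond is cut. An enone is a Michael acceptor and a dipolarophile and cannot be present when a diazo compound and a carbene are in the flask. Cutting here leaves the aryl bromide 14, whose C–Br bond is inert in the key step, and the aryl vinyl ketone 16. The forward Mizoroki–Heck arylation has to give the E-alkene and tolerate a free tertiary alcohol, an aryl ester and the two stereocentres, which are remote from the reacting carbon.

**Core (14 from 8 and 13).** The bonds O1–C2 and C2–C3 are cut. Removing C2 together with ring B leaves the achiral hydroxy dione 8, in which C3 is a ketone, and turns C2 into the carbene carbon of the diazo compound 13. Both stereocentres and the ring then arise in one event from two achiral pieces, and both ketones are already at their final oxidation level. Cuts at C3–C3a, O1–C7a or the C3–acyl bond would each need a preformed stereocentre or a later change of oxidation state. The forward reaction has to: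
- form the O–C bond first (phenol oxygen onto the carbene);
- then form the C–C bond to the ring A-side carbonyl in a five-membered closure, in preference to proton transfer and to a six-membered closure onto the ring C-side carbonyl;
- use one face of that carbonyl and place ring B anti to the aroyl group.

**Dione (8 from 7 from 6).** Both carbonyl oxygens are removed to give the diarylalkyne 6. The two carbons are already joined in an alkyne, so an unsymmetrical benzil is reached without any regiochemical question. The silyl group on O1 is removed last (7 to 8), so that the free phenol, which can add to the ring C-side carbonyl as a ring hemiketal, appears only just before the key step.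

**Alkyne (6 from 5 and 3, 5 from 4).** The aryl–alkyne bond is cut at the ring A carbon that bears iodine in 5. The iodide couples in preference to the bromide, so the C5 handle for the enone arm is in place from the start. The phenol of 4 must be silylated, since a free ortho-alkynylphenol would cyclise to a benzofuran under the coupling conditions.

**Common aldehyde (3 from 2, 16 from 15 from 2, 2 from 1).** The protected aldehyde 2 serves both ring C and ring D. One-carbon homologation gives alkyne 3; addition of a vinyl-metal reagent and oxidation of the allylic alcohol 15 gives vinyl ketone 16. One protection step thus covers four phenolic oxygens.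

**Diazo compound (13 from 11 from 10 from 9).** The diazo group is traced back to the sulfonylhydrazone 11 of aldehyde 10, which is the pivalate of 9. The base used to release 13 must be non-nucleophilic so that the aryl ester survives.

## Alternatives that were turned down

**Alternative 1: Darzens oxirane as a stereochemical relay.**
- Disconnection: C2–C3 is formed together with a temporary C3–O oxirane bond; O1–C2 is made later by opening the oxirane at C2 with the ring A phenoxide, with inversion.
- Forward key step: under a chiral quaternary ammonium phase-transfer catalyst, the enolate of the α-chloro ketone A1 adds to 4-(methoxymethoxy)benzaldehyde A2, and the aldolate displaces chloride to give the trans epoxy ketone A3 (C3 as in the target, C2 inverted).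
- For it: the asymmetric Darzens condensation of α-chloro ketones with aryl aldehydes is an established reaction type. No diazo compound is needed, and A3 is a robust, isolable carrier of both centres. On precedent for the enantio-determining step it is stronger than the chosen route.
- Against it:
  - the enolate of A1 is that of a tertiary α-aryl α-chloro ketone, so the oxirane carbon C3 is fully substituted, which is at the edge of what such catalysts handle, and the enolate geometry is not fixed;
  - the relay requires the phenoxide, tethered through C3, to attack C2 from the side opposite the oxirane oxygen, with the oxirane C–C bond inside the new five-membered ring, a strained trajectory;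
  - C2 carries an electron-rich aryl group, so ionisation of the C2–O bond competes, which would leak the configuration or trigger a 1,2-shift;
  - A1 needs its own synthesis, and desilylation and ring closure are extra steps.
- Comparison: the chosen route offers both bonds and both centres in one operation, with the final relative configuration set directly and not through an invertive step.

**Alternative 2: Fluoroaryl Grignard reagent as a benzyne equivalent.**
- Disconnection: C3–C3a and O1–C7a, so ring A is attached last.
- Forward key step: the Grignard reagent A5 deprotonates the hydroxyl of the α-hydroxy ketone A4 and adds to the ketone of the resulting Mg-alkoxide chelate (C3–C3a); the C2 alkoxide then displaces the ortho fluoride, activated by the para nitrile (O1–C7a), to give A6.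
- For it: every elementary step is known. The chelate model predicts attack anti to ring B, which after ring closure places ring B cis to the hydroxyl, as required. The absolute configuration comes from a secondary carbinol that standard asymmetric methods can supply, and the regiochemistry of the ring closure is unambiguous. On precedent and predictability it is stronger than the chosen route.
- Against it:
  - the stereocentre of A4 is benzylic and α to a ketone, so it is easily enolised by the basic reagent;
  - the ketone of A4 is an α-aryl enone, open to conjugate addition;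
  - the nitrile of A5 can be attacked by its own carbanion;
  - the aroyl group is only present as a 1-arylvinyl group and the enone arm only as a nitrile, so an alkene cleavage in the presence of electron-rich arenes, a nitrile reduction and an olefination all follow the key step.
- Comparison: the route would be roughly twice as long after the key step. The chosen route keeps both ketones at the right oxidation level throughout and reaches the target three steps after the key step.

**Alternative 3: Norrish–Yang photocyclisation.**
- Disconnection: C2–C3 only; O1–C2 is already present as a benzyl aryl ether.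
- Forward key step: visible light (about 420 nm) excites the 1,2-dione of A7; the C3 carbonyl oxygen abstracts a benzylic hydrogen from C2, and the 1,5-biradical couples to A8.
- For it: it is the shortest route, needs no metal and no diazo compound, and belongs to a known reaction type (photocyclisation of ortho-benzyloxyaryl ketones). The yellow dione is excited selectively, because the product ketone does not absorb at that wavelength. On simplicity and precedent it is stronger than the chosen route.
- Against it:
  - a triplet biradical offers no handle for absolute control, so the product is racemic unless a chiral template is found, and half the material is lost on resolution;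
  - the diastereoselectivity of biradical coupling rests on conformational effects only;
  - the α-hydroxy ketone product is itself prone to photochemical α-cleavage on over-irradiation.
- Comparison: the chosen route offers catalytic enantiocontrol through the chelated dione, in exchange for a key step that is not yet known. This photocyclisation is kept as the fallback for the key step.

Key step: step 10

Assumption: which antipode of the N,N′-dioxide ligand leads to the (2S,3S) product cannot be predicted with confidence; the route is written for the ligand from L-pipecolic acid, and the ligand from D-pipecolic acid is to be used if the opposite enantiomer forms.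

## Route

Step 1
Reactants: 1 2,4-dihydroxybenzaldehyde
Product: 2 2,4-bis(methoxymethoxy)benzaldehyde
Conditions: NaH (2.4 equiv), MOMCl (2.4 equiv), DMF, 0 °C → rt
Reagents that add atoms: chloromethyl methyl ether (MOMCl), COCCl
Why: Williamson-type O-alkylation of both phenoxides; NaH is used because the chelated 2-hydroxyl resists weaker bases, and the resulting acetal ethers are stable to the basic, oxidative and organometallic steps that follow.

Step 2
Reactants: 2 2,4-bis(methoxymethoxy)benzaldehyde
Product: 3 1-ethynyl-2,4-bis(methoxymethoxy)benzene
Conditions: dimethyl (1-diazo-2-oxopropyl)phosphonate, K2CO3, MeOH, rt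
Reagents that add atoms: dimethyl (1-diazo-2-oxopropyl)phosphonate (Ohira–Bestmann reagent), COP(=O)(OC)C(=[N+]=[N-])C(C)=O
Why: Seyferth–Gilbert homologation in the Ohira–Bestmann variant: methanolysis of the acetyl group releases the diazomethylphosphonate anion, which olefinates the aldehyde, and loss of dinitrogen with a 1,2-hydride shift gives the terminal alkyne under mild base.

Step 3
Reactants: 4 4-bromo-2-iodophenol
Product: 5 (4-bromo-2-iodophenoxy)(tert-butyl)dimethylsilane
Conditions: TBSCl, imidazole, DMF, rt
Reagents that add atoms: tert-butyldimethylsilyl chloride (TBSCl), CC(C)(C)[Si](C)(C)Cl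
Why: Silylation of the phenol; a free ortho-alkynylphenol would cyclise to a benzofuran under the PdCl2(PPh3)2/CuI conditions of the next step, and the silyl group can later be removed with fluoride without touching the acetals.

Step 4
Reactants: 5 (4-bromo-2-iodophenoxy)(tert-butyl)dimethylsilane, 3 1-ethynyl-2,4-bis(methoxymethoxy)benzene
Product: 6 tert-butyl(4-bromo-2-{[2,4-bis(methoxymethoxy)phenyl]ethynyl}phenoxy)dimethylsilane
Conditions: PdCl2(PPh3)2 (2 mol%), CuI (4 mol%), Et3N, THF, rt
Reagents that add atoms: none
Why: Sonogashira coupling; oxidative addition into the C–I bond is much faster than into the C–Br bond at room temperature, so the bromide para to oxygen should be carried through untouched.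

Step 5
Reactants: 6 tert-butyl(4-bromo-2-{[2,4-bis(methoxymethoxy)phenyl]ethynyl}phenoxy)dimethylsilane
Product: 7 1-[5-bromo-2-(tert-butyldimethylsilyloxy)phenyl]-2-[2,4-bis(methoxymethoxy)phenyl]ethane-1,2-dione
Conditions: KMnO4, NaHCO3, MgSO4, acetone/H2O, rt
Reagents that add atoms: potassium permanganate, [K+].[O-][Mn](=O)(=O)=O
Why: Permanganate oxidation of a diarylalkyne to a benzil under buffered, near-neutral conditions; the cyclic manganate ester collapses to the 1,2-dione, and the silyl ether, acetals and aryl bromide should be inert.

Step 6
Reactants: 7 1-[5-bromo-2-(tert-butyldimethylsilyloxy)phenyl]-2-[2,4-bis(methoxymethoxy)phenyl]ethane-1,2-dione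
Product: 8 1-(5-bromo-2-hydroxyphenyl)-2-[2,4-bis(methoxymethoxy)phenyl]ethane-1,2-dione
Conditions: TBAF, AcOH, THF, 0 °C
Reagents that add atoms: none
Why: Fluoride-mediated cleavage of the aryl silyl ether; acetic acid buffers the phenoxide so that the base-sensitive dione is not exposed to unbuffered fluoride, and the open dione form is expected to dominate because the ring C-side ketone is deactivated by two alkoxy donors.

Step 7
Reactants: 9 4-hydroxybenzaldehyde
Product: 10 4-formylphenyl pivalate
Conditions: PivCl, Et3N, DMAP (cat.), CH2Cl2, 0 °C → rt
Reagents that add atoms: pivaloyl chloride, CC(C)(C)C(Cl)=O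
Why: DMAP-catalysed O-acylation; the acyl group lowers the donor strength of the para oxygen, which should make the later diazo compound less prone to self-decomposition, and the hindered ester withstands non-nucleophilic bases.

Step 8
Reactants: 10 4-formylphenyl pivalate
Product: 11 4-{(E)-[2-(4-methylbenzenesulfonyl)hydrazinylidene]methyl}phenyl pivalate
Conditions: TsNHNH2, MeOH, rt
Reagents that add atoms: 4-methylbenzenesulfonohydrazide, Cc1ccc(cc1)S(=O)(=O)NN
Why: Condensation of an aldehyde with a sulfonyl hydrazide; the weakly nucleophilic hydrazide attacks only the aldehyde and leaves the aryl ester alone, and the E-hydrazone should crystallise from the medium.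

Step 9
Reactants: 11 4-{(E)-[2-(4-methylbenzenesulfonyl)hydrazinylidene]methyl}phenyl pivalate
Product: 13 4-(diazomethyl)phenyl pivalate, via sodium tosylhydrazonide 12 (not isolated)
Conditions: NaH (1.0 equiv), THF, 0 °C; then BnEt3NCl (10 mol%), toluene, 40 °C, dark; filter, ice-water wash, dry (Na2SO4); titrated toluene solution kept at −20 °C and used the same day
Reagents that add atoms: none
Why: Bamford–Stevens reaction: the N-sodio salt expels sulfinate on gentle warming under phase-transfer assistance to give the aryldiazomethane; NaH instead of an alkoxide keeps the aryl ester intact, and the wash removes salts that would bind the Lewis acid of the next step.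

Step 10
Reactants: 8 1-(5-bromo-2-hydroxyphenyl)-2-[2,4-bis(methoxymethoxy)phenyl]ethane-1,2-dione, 13 4-(diazomethyl)phenyl pivalate
Product: 14 4-{(2S,3S)-5-bromo-3-hydroxy-3-[2,4-bis(methoxymethoxy)benzoyl]-2,3-dihydro-1-benzofuran-2-yl}phenyl pivalate (ring B cis to the C3 hydroxyl)
Conditions: Sc(OTf)3 (10 mol%), chiral N,N′-dioxide ligand L-PiPr2 (from L-pipecolic acid, 2,6-diisopropylanilide arms, propane-1,3-diyl linker; 11 mol%), Rh2(OAc)4 (2 mol%), 4 Å MS, CH2Cl2, −20 °C; 13 (2 equiv, toluene solution) by syringe pump over 6 h
Reagents that add atoms: none
Why: Proposed new method: Rh2(OAc)4 takes dinitrogen out of 13 to give an electrophilic benzylidene carbene; the phenol oxygen of 8 adds to it (O1–C2), and the benzylic carbon of the resulting Rh2(OAc)4-bound oxonium ylide then attacks the adjacent ketone (C2–C3) before the usual 1,2-proton shift can occur. The closest known reaction type is the Rh2(OAc)4-catalysed O–H insertion of aryl diazoacetates into 2-hydroxyaryl ketones with intramolecular aldol capture of the ylide; new here is a donor-only carbene, whose ylide has no ester to hold it as an enol and must therefore be captured while still metal-bound. The one new ring (O1, C2, C3, C3a, C7a) closes in the 5-exo-trig mode, the attacked C=O lying outside the ring, and a six-membered closure onto the other carbonyl is disfavoured because that ketone is deactivated by two alkoxy donors on ring C. C3 is controlled by the Sc(OTf)3/N,N′-dioxide chelate of the open 1,2-dione, whose anilide arms leave one face of the ring A-side carbonyl accessible. C2 is controlled relative to C3 in the same transition state, the ylide carbon turning ring B away from the Sc(OTf)3-bound aroyl group and toward the small developing alkoxide, which gives the ring B/hydroxyl-cis (2S,3S) isomer. Three selectivities are needed: C–C capture over proton transfer, secured by the ketone lying five atoms from the ylide carbon as the activated half of a dione; phenol attack over carbonyl-ylide formation, secured by the Sc(OTf)3 centre occupying both carbonyl oxygens and freeing the phenol from its hydrogen bond; and carbene formation over direct Lewis-acid-mediated addition of the nucleophilic diazo carbon to the dione, secured by slow addition of 13 at low temperature onto Rh2(OAc)4, which consumes it much faster, and by the acyloxy group, which lowers the nucleophilicity of the diazo carbon. The ring hemiketal tautomer of 8 is expected to be drawn back into the open form by the same chelation.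

Step 11
Reactants: 2 2,4-bis(methoxymethoxy)benzaldehyde
Product: 15 1-[2,4-bis(methoxymethoxy)phenyl]prop-2-en-1-ol (racemic)
Conditions: CH2=CHMgBr, THF, −78 → 0 °C; aq. NH4Cl
Reagents that add atoms: vinylmagnesium bromide, C=C[Mg]Br
Why: Grignard 1,2-addition to an aldehyde without α-hydrogens; the new carbinol centre is racemic, which does not matter because it is oxidised in the next step.

Step 12
Reactants: 15 1-[2,4-bis(methoxymethoxy)phenyl]prop-2-en-1-ol
Product: 16 1-[2,4-bis(methoxymethoxy)phenyl]prop-2-en-1-one
Conditions: MnO2 (activated, excess), CH2Cl2, rt; filtered, kept cold with BHT and used promptly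
Reagents that add atoms: none
Why: Selective MnO2 oxidation of an alcohol that is both benzylic and allylic, under neutral heterogeneous conditions that avoid the acids and bases which polymerise aryl vinyl ketones.

Step 13
Reactants: 14 4-{(2S,3S)-5-bromo-3-hydroxy-3-[2,4-bis(methoxymethoxy)benzoyl]-2,3-dihydro-1-benzofuran-2-yl}phenyl pivalate, 16 1-[2,4-bis(methoxymethoxy)phenyl]prop-2-en-1-one
Product: 17 4-{(2S,3S)-3-hydroxy-3-[2,4-bis(methoxymethoxy)benzoyl]-5-[(E)-3-(2,4-bis(methoxymethoxy)phenyl)-3-oxoprop-1-en-1-yl]-2,3-dihydro-1-benzofuran-2-yl}phenyl pivalate
Conditions: Pd2(dba)3 (2.5 mol%), [HP(t-Bu)3]BF4 (10 mol%), Cy2NMe (1.5 equiv), 16 (2.5 equiv), BHT (cat.), 1,4-dioxane, 50 °C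
Reagents that add atoms: none
Why: Mizoroki–Heck reaction: the bulky trialkylphosphine allows oxidative addition into the electron-rich C–Br bond at moderate temperature, syn carbopalladation and syn β-hydride elimination give the E-enone, and the hindered amine neither adds to the enone nor cleaves the ester; the stereocentres are remote and are not touched.

Step 14
Reactants: 17 4-{(2S,3S)-3-hydroxy-3-[2,4-bis(methoxymethoxy)benzoyl]-5-[(E)-3-(2,4-bis(methoxymethoxy)phenyl)-3-oxoprop-1-en-1-yl]-2,3-dihydro-1-benzofuran-2-yl}phenyl pivalate
Product: 18 (E)-3-{(2S,3S)-3-hydroxy-2-(4-hydroxyphenyl)-3-[2,4-bis(methoxymethoxy)benzoyl]-2,3-dihydro-1-benzofuran-5-yl}-1-[2,4-bis(methoxymethoxy)phenyl]prop-2-en-1-one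
Conditions: K2CO3 (1.2 equiv), MeOH/THF, 0 °C → rt, argon; aq. NH4Cl
Reagents that add atoms: none
Why: Methanolysis of the aryl ester, whose phenoxide is a good leaving group; the acetals are inert to base and, with the 2′-oxygen of ring D still capped, the chalcone cannot close to a flavanone. The base is kept near one equivalent and the mixture cold so that the freed ring B phenoxide has little chance to open the C2–O1 bond through a quinone methide.

Step 15
Reactants: 18 (E)-3-{(2S,3S)-3-hydroxy-2-(4-hydroxyphenyl)-3-[2,4-bis(methoxymethoxy)benzoyl]-2,3-dihydro-1-benzofuran-5-yl}-1-[2,4-bis(methoxymethoxy)phenyl]prop-2-en-1-one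
Product: 19 (E)-3-[(2S,3S)-3-(2,4-dihydroxybenzoyl)-3-hydroxy-2-(4-hydroxyphenyl)-2,3-dihydro-1-benzofuran-5-yl]-1-(2,4-dihydroxyphenyl)prop-2-en-1-one
Conditions: 3 M aq. HCl, MeOH, 40 °C; NaHCO3 quench
Reagents that add atoms: none
Why: Acid-catalysed transacetalisation of the four aryl methoxymethyl ethers to the solvent; mild acid and moderate temperature are chosen so that the C2–O1 bond should not ionise and the 2′-hydroxychalcone should not cyclise, and C3 cannot ionise because of the adjacent carbonyl.

## Compound list

1 | 2,4-dihydroxybenzaldehyde | O=Cc1ccc(O)cc1O | starting material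
2 | 2,4-bis(methoxymethoxy)benzaldehyde | O=Cc1ccc(OCOC)cc1OCOC | intermediate
3 | 1-ethynyl-2,4-bis(methoxymethoxy)benzene | C#Cc1ccc(OCOC)cc1OCOC | intermediate
4 | 4-bromo-2-iodophenol | Oc1ccc(Br)cc1I | starting material
5 | (4-bromo-2-iodophenoxy)(tert-butyl)dimethylsilane | CC(C)(C)[Si](C)(C)Oc1ccc(Br)cc1I | intermediate
6 | tert-butyl(4-bromo-2-{[2,4-bis(methoxymethoxy)phenyl]ethynyl}phenoxy)dimethylsilane | CC(C)(C)[Si](C)(C)Oc1ccc(Br)cc1C#Cc1ccc(OCOC)cc1OCOC | intermediate
7 | 1-[5-bromo-2-(tert-butyldimethylsilyloxy)phenyl]-2-[2,4-bis(methoxymethoxy)phenyl]ethane-1,2-dione | CC(C)(C)[Si](C)(C)Oc1ccc(Br)cc1C(=O)C(=O)c1ccc(OCOC)cc1OCOC | intermediate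
8 | 1-(5-bromo-2-hydroxyphenyl)-2-[2,4-bis(methoxymethoxy)phenyl]ethane-1,2-dione | Oc1ccc(Br)cc1C(=O)C(=O)c1ccc(OCOC)cc1OCOC | intermediate
9 | 4-hydroxybenzaldehyde | O=Cc1ccc(O)cc1 | starting material
10 | 4-formylphenyl pivalate | O=Cc1ccc(OC(=O)C(C)(C)C)cc1 | intermediate
11 | 4-{(E)-[2-(4-methylbenzenesulfonyl)hydrazinylidene]methyl}phenyl pivalate | CC(C)(C)C(=O)Oc1ccc(/C=N/NS(=O)(=O)c2ccc(C)cc2)cc1 | intermediate
12 | sodium salt of 11 (sodium tosylhydrazonide) | [Na+].CC(C)(C)C(=O)Oc1ccc(/C=N/[N-]S(=O)(=O)c2ccc(C)cc2)cc1 | intermediate
13 | 4-(diazomethyl)phenyl pivalate | [N-]=[N+]=Cc1ccc(OC(=O)C(C)(C)C)cc1 | intermediate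
14 | 4-{(2S,3S)-5-bromo-3-hydroxy-3-[2,4-bis(methoxymethoxy)benzoyl]-2,3-dihydro-1-benzofuran-2-yl}phenyl pivalate | Brc1ccc2c(c1)[C@@](O)(C(=O)c1ccc(OCOC)cc1OCOC)[C@H](c1ccc(OC(=O)C(C)(C)C)cc1)O2 | intermediate
15 | 1-[2,4-bis(methoxymethoxy)phenyl]prop-2-en-1-ol (racemic) | C=CC(O)c1ccc(OCOC)cc1OCOC | intermediate
16 | 1-[2,4-bis(methoxymethoxy)phenyl]prop-2-en-1-one | C=CC(=O)c1ccc(OCOC)cc1OCOC | intermediate
17 | 4-{(2S,3S)-3-hydroxy-3-[2,4-bis(methoxymethoxy)benzoyl]-5-[(E)-3-(2,4-bis(methoxymethoxy)phenyl)-3-oxoprop-1-en-1-yl]-2,3-dihydro-1-benzofuran-2-yl}phenyl pivalate | O=C(/C=C/c1ccc2c(c1)[C@@](O)(C(=O)c1ccc(OCOC)cc1OCOC)[C@H](c1ccc(OC(=O)C(C)(C)C)cc1)O2)c1ccc(OCOC)cc1OCOC | intermediate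
18 | (E)-3-{(2S,3S)-3-hydroxy-2-(4-hydroxyphenyl)-3-[2,4-bis(methoxymethoxy)benzoyl]-2,3-dihydro-1-benzofuran-5-yl}-1-[2,4-bis(methoxymethoxy)phenyl]prop-2-en-1-one | O=C(/C=C/c1ccc2c(c1)[C@@](O)(C(=O)c1ccc(OCOC)cc1OCOC)[C@H](c1ccc(O)cc1)O2)c1ccc(OCOC)cc1OCOC | intermediate
19 | (E)-3-[(2S,3S)-3-(2,4-dihydroxybenzoyl)-3-hydroxy-2-(4-hydroxyphenyl)-2,3-dihydro-1-benzofuran-5-yl]-1-(2,4-dihydroxyphenyl)prop-2-en-1-one | O=C(/C=C/c1ccc2c(c1)[C@@](O)(C(=O)c1ccc(O)cc1O)[C@H](c1ccc(O)cc1)O2)c1ccc(O)cc1O | target

## Step count and least certain steps

Total: 15 steps. Longest linear sequence: 9 steps (steps 1, 2, 4, 5, 6, 10, 13, 14, 15, from 1 to 19).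

**Step 10 (key step, proposed new method).**
- What may go wrong:
  - proton transfer within the ylide before the C–C bond forms, which ends in plain O–H insertion;
  - direct addition of the nucleophilic diazo carbon to the Sc(OTf)3-activated dione without Rh2(OAc)4, followed by acyl migration;
  - carbene dimerisation;
  - poor facial selectivity, if the C–C bond forms from an ylide that is still bound to Rh2(OAc)4 and sits outside the chiral pocket.
- Fallback (known chemistry; sets out from 8 and 10, returns at 14): 10 is reduced with NaBH4 in MeOH at 0 °C to 4-(hydroxymethyl)phenyl pivalate F1. Mitsunobu etherification of phenol 8 with F1 (PPh3, DIAD, THF) gives the benzyl ether 4-({4-bromo-2-[2-(2,4-bis(methoxymethoxy)phenyl)-2-oxoacetyl]phenoxy}methyl)phenyl pivalate F2. Irradiation of F2 at about 420 nm in degassed benzene brings about the Norrish–Yang cyclisation (hydrogen abstraction from the benzylic carbon by the ring A-side carbonyl, then coupling of the 1,5-biradical) to racemic 14 F3. Closure is expected to favour ring B syn to the hydroxyl. Preparative chromatography on a chiral stationary phase then gives 14. Plain O–H insertion in step 10 would deliver the same ether, so material lost in that way can enter this sequence.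

**Step 9.**
- What may go wrong: loss of the aryl ester under the basic conditions; thermal decay of the diazo compound (azine formation) while the salt is fragmented at 40 °C; carry-over of ammonium or sulfinate salts that deactivate the Lewis acid of step 10.
- Fallback (sets out from 10, returns at 13): 10 is condensed with 2-(trifluoromethyl)benzenesulfonohydrazide in MeOH to the hydrazone 4-{(E)-[2-(2-(trifluoromethyl)benzenesulfonyl)hydrazinylidene]methyl}phenyl pivalate F4. NaH in CH2Cl2 at −40 °C gives its sodium salt F5, which fragments below 0 °C; cold filtration from the sulfinate gives a solution of 13 without heating and without a phase-transfer salt.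

**Step 13.**
- What may go wrong: base- or radical-induced oligomerisation of the vinyl ketone faster than carbopalladation, and slow oxidative addition into the electron-rich C–Br bond.
- Fallback (sets out from 14, returns at 17): Stille vinylation of 14 (Bu3SnCH=CH2, Pd(PPh3)4, toluene, 90 °C) gives 4-{(2S,3S)-5-ethenyl-3-hydroxy-3-[2,4-bis(methoxymethoxy)benzoyl]-2,3-dihydro-1-benzofuran-2-yl}phenyl pivalate F6. Cross-metathesis of F6 with 16 (second-generation Hoveyda–Grubbs catalyst RuCl2(SIMes)(=CH-C6H4-2-OiPr), CH2Cl2, 40 °C) then forms the E-enone 17 under neutral conditions.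

**Step 15.**
- What may go wrong: acid-promoted ionisation of the C2–O1 bond once ring B carries a free para-hydroxyl, which would cause epimerisation at C2 or solvolytic ring opening; to a lesser degree, flavanone closure of the chalcone.
- Fallback (sets out from 17, returns at 19): the order of unmasking is reversed. The acetals of 17 are removed first (3 M aq. HCl, MeOH, 40 °C) with the pivalate still on ring B, where it lowers the electron density at C2. This gives 4-{(2S,3S)-3-(2,4-dihydroxybenzoyl)-5-[(E)-3-(2,4-dihydroxyphenyl)-3-oxoprop-1-en-1-yl]-3-hydroxy-2,3-dihydro-1-benzofuran-2-yl}phenyl pivalate F7. A brief methanolysis (K2CO3, MeOH, 0 °C, argon, then mild acid quench) gives 19.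

## Further compounds

F1 | step 10 | 4-(hydroxymethyl)phenyl pivalate | OCc1ccc(OC(=O)C(C)(C)C)cc1
F2 | step 10 | 4-({4-bromo-2-[2-(2,4-bis(methoxymethoxy)phenyl)-2-oxoacetyl]phenoxy}methyl)phenyl pivalate | Brc1ccc(OCc2ccc(OC(=O)C(C)(C)C)cc2)c(c1)C(=O)C(=O)c1ccc(OCOC)cc1OCOC
F3 | step 10 | racemic 14 (both enantiomers, ring B cis to hydroxyl) | Brc1ccc2c(c1)[C@@](O)(C(=O)c1ccc(OCOC)cc1OCOC)[C@H](c1ccc(OC(=O)C(C)(C)C)cc1)O2.Brc1ccc2c(c1)[C@](O)(C(=O)c1ccc(OCOC)cc1OCOC)[C@@H](c1ccc(OC(=O)C(C)(C)C)cc1)O2
F4 | step 9 | 4-{(E)-[2-(2-(trifluoromethyl)benzenesulfonyl)hydrazinylidene]methyl}phenyl pivalate | CC(C)(C)C(=O)Oc1ccc(/C=N/NS(=O)(=O)c2ccccc2C(F)(F)F)cc1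
F5 | step 9 | sodium salt of F4 | [Na+].CC(C)(C)C(=O)Oc1ccc(/C=N/[N-]S(=O)(=O)c2ccccc2C(F)(F)F)cc1
F6 | step 13 | 4-{(2S,3S)-5-ethenyl-3-hydroxy-3-[2,4-bis(methoxymethoxy)benzoyl]-2,3-dihydro-1-benzofuran-2-yl}phenyl pivalate | C=Cc1ccc2c(c1)[C@@](O)(C(=O)c1ccc(OCOC)cc1OCOC)[C@H](c1ccc(OC(=O)C(C)(C)C)cc1)O2
F7 | step 15 | 4-{(2S,3S)-3-(2,4-dihydroxybenzoyl)-5-[(E)-3-(2,4-dihydroxyphenyl)-3-oxoprop-1-en-1-yl]-3-hydroxy-2,3-dihydro-1-benzofuran-2-yl}phenyl pivalate | O=C(/C=C/c1ccc2c(c1)[C@@](O)(C(=O)c1ccc(O)cc1O)[C@H](c1ccc(OC(=O)C(C)(C)C)cc1)O2)c1ccc(O)cc1O
A1 | alternative 1 | 2-[5-bromo-2-(triisopropylsilyloxy)phenyl]-2-chloro-1-[2,4-bis(methoxymethoxy)phenyl]ethan-1-one (racemic) | Brc1ccc(O[Si](C(C)C)(C(C)C)C(C)C)c(c1)C(Cl)C(=O)c1ccc(OCOC)cc1OCOC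
A2 | alternative 1 | 4-(methoxymethoxy)benzaldehyde | O=Cc1ccc(OCOC)cc1
A3 | alternative 1 | [2,4-bis(methoxymethoxy)phenyl]{2-[5-bromo-2-(triisopropylsilyloxy)phenyl]-3-[4-(methoxymethoxy)phenyl]oxiran-2-yl}methanone, aroyl trans to the 3-aryl group, enantiomer as drawn | Brc1ccc(O[Si](C(C)C)(C(C)C)C(C)C)c(c1)[C@]1(C(=O)c2ccc(OCOC)cc2OCOC)O[C@@H]1c1ccc(OCOC)cc1
A4 | alternative 2 | (S)-1-hydroxy-1-[4-(methoxymethoxy)phenyl]-3-[2,4-bis(methoxymethoxy)phenyl]but-3-en-2-one | C=C(c1ccc(OCOC)cc1OCOC)C(=O)[C@H](c1ccc(OCOC)cc1)O
A5 | alternative 2 | (5-cyano-2-fluorophenyl)magnesium chloride | N#Cc1ccc(F)c(c1)[Mg]Cl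
A6 | alternative 2 | 3-hydroxy-3-{1-[2,4-bis(methoxymethoxy)phenyl]ethenyl}-2-[4-(methoxymethoxy)phenyl]-2,3-dihydro-1-benzofuran-5-carbonitrile, C2 and C3 arranged as in the target | N#Cc1ccc2c(c1)[C@@](O)(C(=C)c1ccc(OCOC)cc1OCOC)[C@H](c1ccc(OCOC)cc1)O2
A7 | alternative 3 | 1-(5-bromo-2-{[4-(tert-butyldimethylsilyloxy)phenyl]methoxy}phenyl)-2-[2,4-bis(tert-butyldimethylsilyloxy)phenyl]ethane-1,2-dione | Brc1ccc(OCc2ccc(O[Si](C)(C)C(C)(C)C)cc2)c(c1)C(=O)C(=O)c1ccc(O[Si](C)(C)C(C)(C)C)cc1O[Si](C)(C)C(C)(C)C
A8 | alternative 3 | (2S,3S)-5-bromo-3-hydroxy-3-[2,4-bis(tert-butyldimethylsilyloxy)benzoyl]-2-[4-(tert-butyldimethylsilyloxy)phenyl]-2,3-dihydro-1-benzofuran | Brc1ccc2c(c1)[C@@](O)(C(=O)c1ccc(O[Si](C)(C)C(C)(C)C)cc1O[Si](C)(C)C(C)(C)C)[C@H](c1ccc(O[Si](C)(C)C(C)(C)C)cc1)O2
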